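The runs are calculated with made-up constants, noise included.

The pitfall I saw in this row was to take a larger charge of solid substrate for a larger amount of target within the hour. The solid substrate starts undissolved, and the coupling partner turns it into target.

| setting | winter | dawn | noon | blue | green | red |
|---|---|---|---|---|---|---|
| solid substrate | 2.8 mM | 9.3 mM | 26 mM | 3.0 mM | 8.0 mM | 25 mM |
| coupling partner | 22.5 mM | 22.5 mM | 22.5 mM | 22.5 mM | 22.5 mM | 22.5 mM |
| remark | run made earlier | run made earlier | run made earlier |  |  |  |
| time |  |  |  | 1.0 h | 1.0 h | 1.0 h |

- winter (time / min: target / %, solid substrate / %): 5.00: 7.2, 85.8; 10.0: 21.4, 71.1; 15.0: 33.8, 56.8; 30.0: 76.2, 14.2; 60.0: 99.4, 0.1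
- dawn (time / min: target / %, solid substrate / %): 5.00: 2.2, 94.8; 10.0: 6.1, 90.8; 15.0: 9.9, 88.0; 30.0: 23.2, 73.6; 60.0: 46.6, 45.4
- noon (time / min: target / %, solid substrate / %): 5.00: 0, 99.0; 15.0: 3.7, 94.5; 30.0: 7.7, 90.4; 40.0: 10.9, 87.3; 60.0: 13.7, 78.3

(each reading ± 0.5 percentage points)

- as a solid, counted per litre of solution: solid substrate
- at the start none of the solid substrate is in solution
- "hardly changes" means that all values lie within two and a half points (for a concentration: within two and a half percent of the largest)

- [target] at the end for blue, green, red, in this order
- the course of these numbers from the first flask to the last (hardly changes / falls all the way / rises all the way / falls, then rises / rises, then falls)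

I reckoned with the rate v of target formation. Between 10.0 min and 30.0 min the dawn run gave v = 0.0795 mM min⁻¹, and the winter run over the same span gave 0.0767 mM min⁻¹. The noon run gave 0.0749 mM min⁻¹ between 15.0 min and 40.0 min. These rates stood beside charges from 2.8 mM to 26 mM, so I let the dawn rate stand for the flask. Held for 1.0 h, it makes 4.77 mM. I called this C, the hour's capacity, the target made in the hour at the unslowed rate.

The readings show two slowings. The first is a start-up lag: the noon run read 0 percent at 5.00 min. The second is a late sag. Dawn's v between 30.0 min and 60.0 min read 0.0725 mM min⁻¹, and noon's read 0.0364 mM min⁻¹ after 40.0 min, but that noon figure is the difference of two readings, each scattered by 0.5 percentage points, so I took it as a sign of a sag and not as its size. Accumulated over the hour, dawn ended at 0.908 of C and noon at 0.747 of C.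

Control changes hands where the charge crosses C. Blue's charge is below C and below the coupling partner's, so there the solid substrate is the limiting reagent, and at v it needs 37.7 min. Green and red stand above C, so I took dawn's share for green, 4.33 mM, and noon's for red, 3.56 mM.

The forecast gave 2.97 mM, 4.4 mM and 3.7 mM, a course that rises, then falls, slightly above mine in green and red. Its ground: “Extra substrate seems to feed a side path”.

The flasks gave 2.97 mM, 4.32 mM and 3.77 mM, a course that rises, then falls.

    solid substrate + target → side product (k = 0.00490 L mol⁻¹ s⁻¹)
    dissolved substrate + coupling partner → target (k = 0.250 L mol⁻¹ s⁻¹)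
    solid substrate ⇌ dissolved substrate, rate k3*(cs3 - [dissolved substrate]) while solid is left; crystals form when [dissolved substrate] > cs3 (solubility = 9.10 mM, k = 1.50 × 10⁻⁴ s⁻¹)

At the end, red held 5.75% of its charge as side product, a share in which each side product counts as two, while green held 4.28%. Measured against C, green fell short by 0.450 mM and red by 1.00 mM.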